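The blue run is slow: it takes 25.0 min to make 48.4% target, so I first ask how much of the catalyst charged can work at all. The substrate and the loading give 2.16 mM of free catalyst, and 0.45 mM of impurity stands against it.

| flask | substrate | coupling partner | free catalyst | impurity | remark |
|---|---|---|---|---|---|
| blue | 0.049 M | 2.5 equiv | 4.4 mol% | 0.45 mM | the very flask that is asked about, followed so far |
| grey | 0.049 M | 5 equiv | 4.4 mol% | 0.45 mM | run made earlier |
| flask | 0.049 M | 2.50 equiv | 4.4 mol% | 0.45 mM |  |

| run | time / min | target / % | substrate / % |
|---|---|---|---|
| blue | 5.00 | 13.3 | 87.8 |
| blue | 10.0 | 24.3 | 73.8 |
| blue | 15.0 | 34.0 | 65.9 |
| blue | 20.0 | 42.3 | 58.0 |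
| blue | 25.0 | 48.4 | 49.7 |
| grey | 2.50 | 7.9 | 94.5 |
| grey | 8.00 | 21.8 | 78.2 |
| grey | 12.0 | 28.0 | 71.0 |
| grey | 20.0 | 45.5 | 56.2 |
| grey | 30.0 | 57.7 | 40.8 |
| grey | 40.0 | 73.0 | 32.9 |

(readings scatter by 1 percentage point)

- steps that have been proposed: coupling partner + free catalyst -> catalyst intermediate A; catalyst intermediate A -> catalyst intermediate B; substrate + catalyst intermediate B -> catalyst intermediate C; catalyst intermediate C -> free catalyst + target; free catalyst + impurity -> spent catalyst
- no earlier run changes the charge of free catalyst; that part of a forecast is a guess

* apparent order in free catalyst when 30% of the substrate are converted (percent change of the rate of making target for one percent more free catalyst charged)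
* apparent order in coupling partner when 30% of the substrate are converted (percent change of the rate of making target for one percent more coupling partner charged)
* factor on the rate of making target when 30% of the substrate are converted if coupling partner is charged twice over

I fold these givens into one number, the poison share 0.209: impurity charged over free catalyst charged, which is the fraction of the catalyst lost if each impurity takes one free catalyst for good. If the rate then follows the catalyst left working, one percent more charge gives one over one minus the poison share percent more working catalyst, so I commit to an order in free catalyst of 1.26.

One number isn't enough, though, as the poison share holds no coupling partner. For that I read the runs: at 20.0 min, twice the coupling partner moves the target from 42.3% in the blue run to 45.5% in the grey run. That gap of 3.2 percentage points, read with a scatter of 1 point per reading, comes to 7.57% of the target in the blue run for a doubled charge, so the order in coupling partner is small.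

The forecast gives 1.2 for free catalyst, below my figure, with 0.12 for coupling partner and a factor of 1.09 on doubling it. Its ground for the catalyst is this: “If poisoning is quick and complete, active catalyst is charge minus impurity”.

The flask gives 1.3 for free catalyst, 0.067 for coupling partner and a factor of 1.03.

    coupling partner + free catalyst → catalyst intermediate A (k = 1.50 /M/s)
    catalyst intermediate A → catalyst intermediate B (k = 1.80 /s)
    substrate + catalyst intermediate B → catalyst intermediate C (k = 0.290 /M/s)
    catalyst intermediate C → free catalyst + target (k = 3.40 /s)
    free catalyst + impurity → spent catalyst (k = 900 /M/s)

The loss of free catalyst to impurity raises the order in free catalyst by 0.264. In the flask asked about, spent catalyst holds 20.9% of the catalyst charged at 0.150 h, with impurity at 0%. In the simulated run with that loss taken away, the poison share is zero and the order is 1.0. One over one minus the poison share is 1.26, and that run's rate stands at 1.26 times the actual one.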